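The esters at O6 and O10 are cut first, then C8=C9 (ring-closing metathesis), then C9–C10 (vinyl addition to a C10 aldehyde), then C1–C2, then C4–isopropyl and C5–C6 (aldol).
Enabling feature: quaternary C1 lies between oxygenated C10 and C2, so C10–C1–C2 is the retron of a semipinacol 1,2-shift. With C2 parked on C10, atoms C1, C10, C2, C3, C4 and C5 form a cyclohexene. Its 1,10-epoxide contracts to the cyclopentane C1–C2–C3–C4–C5 and expels C10 as an aldehyde.
Forward order: six-membered ring from 3-methylanisole, side chain by aldol, isopropyl addition, epoxide, ring contraction to the five-membered ring, then the seven-membered ring by metathesis.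
Stereochemistry: C5/C6 anti comes from a chair boron aldol, with the absolute sense set by a lipase resolution. C4 is set by addition anti to the side chain, C1 by the stereospecific shift (inversion) of an epoxide placed anti to the dioxane, and C10 by a CBS reduction.
The trans ring fusion is secured because C10 and C6 are not yet joined in a ring when C1 becomes quaternary.

Key step: step 9

Remark on the chemistry: carbon labels follow the daucane skeleton of the target and stay with the same atoms in every intermediate. C1 is the quaternary carbon (CH3), C2 and C3 are the cyclopentane CH2 groups, and C4 is the carbinol carbon (isopropyl). C5 is the ring-fusion CH, C6 the anisoyloxy carbon, C7 a CH2, C8=C9 the alkene (CH3 on C8), and C10 the acetoxy carbon.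

Step 1
Reactants: 1 3-methylanisole
Product: 2 1-methoxy-5-methylcyclohexa-1,4-diene
Conditions: Li, NH3 (l), THF, t-BuOH, −78 → −33 °C
Reagents that add atoms: none
Why: Birch reduction of an anisole leaves both the methoxy and the methyl group on double bonds, which gives the unconjugated diene and creates no stereocentre.

Step 2
Reactants: 2 1-methoxy-5-methylcyclohexa-1,4-diene
Product: 3 3-methylcyclohex-3-en-1-one
Conditions: oxalic acid (cat.), THF–H2O, rt
Reagents that add atoms: water O
Why: Mild acid hydrolysis of the enol ether frees the C4 ketone without moving the C1=C10 double bond into conjugation.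

Step 3
Reactants: 4 3-bromobut-3-en-1-ol
Product: 5 3-bromobut-3-enal
Conditions: Dess–Martin periodinane, CH2Cl2, 0 °C, used crude
Reagents that add atoms: none
Why: Dess–Martin oxidation is neutral enough to deliver the β,γ-unsaturated aldehyde before it can isomerise.

Step 4
Reactants: 3 3-methylcyclohex-3-en-1-one; 5 3-bromobut-3-enal
Product: 7 rac-anti-2-(3-bromo-1-hydroxybut-3-en-1-yl)-3-methylcyclohex-3-en-1-one, via dibutylboron dienolate 6 (not isolated)
Conditions: Bu2BOTf, i-Pr2NEt, CH2Cl2, −78 °C; 5, −78 → −20 °C; MeOH, pH 7 buffer, H2O2, 0 °C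
Reagents that add atoms: none
Why: Boron-mediated aldol addition in which soft enolisation removes the doubly activated C5–H and the ring-locked E(O)-dienolate reacts at its α-carbon C5 through a Zimmerman–Traxler chair, which sets C5 and C6 anti and keeps C1=C10 out of conjugation.

Step 5
Reactants: 7 rac-anti-2-(3-bromo-1-hydroxybut-3-en-1-yl)-3-methylcyclohex-3-en-1-one
Product: 8 (2S)-2-[(1S)-3-bromo-1-hydroxybut-3-en-1-yl]-3-methylcyclohex-3-en-1-one
Conditions: Burkholderia cepacia lipase (Amano PS), vinyl acetate, MTBE, 30 °C, stopped past half conversion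
Reagents that add atoms: none
Why: Lipase-catalysed kinetic resolution by acyl transfer, in which by the Kazlauskas rule the (1R)-carbinol (ring as large, bromoallyl as medium group) should be acetylated faster, leaving the (2S,1S)-alcohol.

Step 6
Reactants: 8 (2S)-2-[(1S)-3-bromo-1-hydroxybut-3-en-1-yl]-3-methylcyclohex-3-en-1-one
Product: 9 (1R,2S)-2-[(1S)-3-bromo-1-hydroxybut-3-en-1-yl]-3-methyl-1-(propan-2-yl)cyclohex-3-en-1-ol
Conditions: i-PrMgCl (3 equiv), LaCl3·2LiCl, THF, −78 → 0 °C
Reagents that add atoms: isopropylmagnesium chloride CC(C)[Mg]Cl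
Why: Lanthanide-assisted Grignard 1,2-addition holds back enolisation, retro-aldol cleavage and β-hydride reduction, and the reagent enters opposite the C5 side chain (equatorial attack), which sets C4 with isopropyl trans and hydroxyl cis to C6.

Step 7
Reactants: 9 (1R,2S)-2-[(1S)-3-bromo-1-hydroxybut-3-en-1-yl]-3-methyl-1-(propan-2-yl)cyclohex-3-en-1-ol
Product: 10 (4S,4aS,8aR)-4-(2-bromoprop-2-en-1-yl)-2,2,5-trimethyl-8a-(propan-2-yl)-4a,7,8,8a-tetrahydro-4H-1,3-benzodioxine
Conditions: Me2C(OMe)2, PPTS (cat.), CH2Cl2, rt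
Reagents that add atoms: 2,2-dimethoxypropane COC(C)(C)OC
Why: Acid-catalysed transacetalisation ties the cis-disposed O4 and O6 into a 1,3-dioxane, which protects both hydroxyls at once and locks the carbocycle with isopropyl equatorial and O4 axial.

Step 8
Reactants: 10 (4S,4aS,8aR)-4-(2-bromoprop-2-en-1-yl)-2,2,5-trimethyl-8a-(propan-2-yl)-4a,7,8,8a-tetrahydro-4H-1,3-benzodioxine
Product: 11 1,10-epoxide of 10 with the oxirane oxygen cis to H5 and to the isopropyl group
Conditions: mCPBA, CH2Cl2, 0 °C
Reagents that add atoms: 3-chloroperbenzoic acid OOC(=O)c1cccc(Cl)c1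
Why: Prilezhaev epoxidation takes the electron-rich trisubstituted C1=C10 bond rather than the bromoalkene and comes from the face of H5, because the other face carries the axial O4 and the dioxane ring, which sets C1 and C10.

Step 9
Reactants: 11 1,10-epoxide of 10 with the oxirane oxygen cis to H5 and to the isopropyl group
Product: 12 (4S,4aS,5S,7aR)-4-(2-bromoprop-2-en-1-yl)-2,2,5-trimethyl-7a-(propan-2-yl)hexahydrocyclopenta[d][1,3]dioxine-5-carbaldehyde
Conditions: MeAl(OAr)2 (MABR, Ar = 4-bromo-2,6-di-tert-butylphenyl, 20 mol %), CH2Cl2, −78 → −40 °C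
Reagents that add atoms: none
Why: The bulky aluminium Lewis acid binds the oxirane oxygen, the tertiary C1–O bond ionises while the C10–C2 ring bond shifts from C10 to C1, and C10 collapses to the aldehyde; this is a semipinacol (Meinwald) rearrangement of the type known for 1-methylcyclohexene oxides, which give 1-methylcyclopentanecarbaldehydes. The cyclopentane C1–C2–C3–C4–C5 is closed by this suprafacial three-centre 1,2-alkyl shift, a six-to-five ring contraction in which the old C2–C10 bond serves as the temporary tether, so no exo or endo trajectory onto a planar carbon is involved. C1 is the only new stereocentre: C2 enters anti to the departing oxygen (inversion), so the epoxide on the H5 face places C10 on the face of H5 and isopropyl and the methyl on the face of O4 and C6, which is the trans disposition of C10 and C6 that becomes the trans ring fusion. The step needs alkyl rather than hydride migration and no proton loss: in the chair locked by the equatorial isopropyl group and the cis-fused dioxane the C10–O(Al) bond stays axial and H10 equatorial, so H10 cannot align with the empty orbital at C1 without ring inversion whereas C2 can by further puckering, and the hindered phenoxide ligands are not basic. Capture of the cationic centre by a side-chain alkene is excluded because C8 carries bromine, and capture by oxygen is excluded because O4 and O6 are tied up in the acetal.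

Step 10
Reactants: 12 (4S,4aS,5S,7aR)-4-(2-bromoprop-2-en-1-yl)-2,2,5-trimethyl-7a-(propan-2-yl)hexahydrocyclopenta[d][1,3]dioxine-5-carbaldehyde
Product: 13 (4S,4aS,5S,7aR)-2,2,5-trimethyl-4-(2-methylprop-2-en-1-yl)-7a-(propan-2-yl)hexahydrocyclopenta[d][1,3]dioxine-5-carbaldehyde
Conditions: MeB(OH)2, PdCl2(dppf) (cat.), K2CO3, dioxane–H2O, 80 °C
Reagents that add atoms: methylboronic acid CB(O)O
Why: Suzuki–Miyaura methylation of the 2-bromoalkene turns the deactivating bromine, no longer needed, into the C8 methyl group, and the aldehyde has no α-hydrogen and tolerates aqueous carbonate.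

Step 11
Reactants: 13 (4S,4aS,5S,7aR)-2,2,5-trimethyl-4-(2-methylprop-2-en-1-yl)-7a-(propan-2-yl)hexahydrocyclopenta[d][1,3]dioxine-5-carbaldehyde
Product: 14 1-[(4S,4aS,5S,7aR)-2,2,5-trimethyl-4-(2-methylprop-2-en-1-yl)-7a-(propan-2-yl)hexahydrocyclopenta[d][1,3]dioxin-5-yl]prop-2-en-1-ol (both C10 epimers)
Conditions: CH2=CHMgBr, THF, −78 °C
Reagents that add atoms: vinylmagnesium bromide C=C[Mg]Br
Why: Grignard addition to the neopentyl aldehyde forms C9–C10, and the configuration at C10 is left open here because step 12 erases it.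

Step 12
Reactants: 14 1-[(4S,4aS,5S,7aR)-2,2,5-trimethyl-4-(2-methylprop-2-en-1-yl)-7a-(propan-2-yl)hexahydrocyclopenta[d][1,3]dioxin-5-yl]prop-2-en-1-ol (both C10 epimers)
Product: 15 1-[(4S,4aS,5S,7aR)-2,2,5-trimethyl-4-(2-methylprop-2-en-1-yl)-7a-(propan-2-yl)hexahydrocyclopenta[d][1,3]dioxin-5-yl]prop-2-en-1-one
Conditions: Dess–Martin periodinane, CH2Cl2, 0 °C
Reagents that add atoms: none
Why: Dess–Martin oxidation converges both allylic alcohols on one vinyl ketone.

Step 13
Reactants: 15 1-[(4S,4aS,5S,7aR)-2,2,5-trimethyl-4-(2-methylprop-2-en-1-yl)-7a-(propan-2-yl)hexahydrocyclopenta[d][1,3]dioxin-5-yl]prop-2-en-1-one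
Product: 16 (1R)-1-[(4S,4aS,5S,7aR)-2,2,5-trimethyl-4-(2-methylprop-2-en-1-yl)-7a-(propan-2-yl)hexahydrocyclopenta[d][1,3]dioxin-5-yl]prop-2-en-1-ol
Conditions: (S)-Me-CBS oxazaborolidine (20 mol %), catecholborane, toluene, −78 °C
Reagents that add atoms: none
Why: Corey–Bakshi–Shibata reduction in which quaternary C1 acts as the large and vinyl as the small group, so the (S)-catalyst should give the (10R)-alcohol, the same sense as the Felkin–Anh preference for hydride, while catecholborane at low temperature leaves the alkenes alone.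

Step 14
Reactants: 16 (1R)-1-[(4S,4aS,5S,7aR)-2,2,5-trimethyl-4-(2-methylprop-2-en-1-yl)-7a-(propan-2-yl)hexahydrocyclopenta[d][1,3]dioxin-5-yl]prop-2-en-1-ol
Product: 17 (1R)-1-[(4S,4aS,5S,7aR)-2,2,5-trimethyl-4-(2-methylprop-2-en-1-yl)-7a-(propan-2-yl)hexahydrocyclopenta[d][1,3]dioxin-5-yl]prop-2-en-1-yl acetate
Conditions: Ac2O, Et3N, DMAP (cat.), CH2Cl2, rt
Reagents that add atoms: acetic anhydride CC(=O)OC(C)=O
Why: DMAP-catalysed acetylation installs the O10 ester of the target on the only free hydroxyl with retention at C10.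

Step 15
Reactants: 17 (1R)-1-[(4S,4aS,5S,7aR)-2,2,5-trimethyl-4-(2-methylprop-2-en-1-yl)-7a-(propan-2-yl)hexahydrocyclopenta[d][1,3]dioxin-5-yl]prop-2-en-1-yl acetate
Product: 18 O4,O6-isopropylidene acetal of 19 (tricyclic, 1S,4R,5S,6S,10R)
Conditions: second-generation Hoveyda–Grubbs catalyst RuCl2(H2IMes)(=CH-C6H4-2-O-i-Pr) (5–10 mol %), toluene, 80 °C
Reagents that add atoms: none
Why: Ring-closing metathesis in which ruthenium loads on the monosubstituted vinyl group and closes onto the 1,1-disubstituted alkene, forming the trisubstituted C8=C9 bond of the seven-membered ring with loss of ethene and touching no stereocentre.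

Step 16
Reactants: 18 O4,O6-isopropylidene acetal of 19 (tricyclic, 1S,4R,5S,6S,10R)
Product: 19 (3R,3aS,4S,8R,8aS)-3,4-dihydroxy-6,8a-dimethyl-3-(propan-2-yl)-1,2,3,3a,4,5,8,8a-octahydroazulen-8-yl acetate
Conditions: AcOH–H2O (4:1), 40 °C
Reagents that add atoms: none
Why: Mild acid hydrolysis of the acetonide frees O4 and O6 under conditions that the secondary allylic acetate and the tertiary alcohol should survive.

Step 17
Reactants: 19 (3R,3aS,4S,8R,8aS)-3,4-dihydroxy-6,8a-dimethyl-3-(propan-2-yl)-1,2,3,3a,4,5,8,8a-octahydroazulen-8-yl acetate; 20 4-methoxybenzoyl chloride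
Product: 21 (3R,3aS,4S,8R,8aS)-8-acetoxy-3-hydroxy-6,8a-dimethyl-3-(propan-2-yl)-1,2,3,3a,4,5,8,8a-octahydroazulen-4-yl 4-methoxybenzoate (target)
Conditions: Et3N, DMAP, CH2Cl2, rt
Reagents that add atoms: none
Why: DMAP-catalysed acylation selects the secondary equatorial O6 over the tertiary O4 and proceeds with retention at C6.

Compound list
1 | 3-methylanisole | COc1cccc(C)c1 | starting material
2 | 1-methoxy-5-methylcyclohexa-1,4-diene | COC1=CCC=C(C)C1 | intermediate
3 | 3-methylcyclohex-3-en-1-one | CC1=CCCC(=O)C1 | intermediate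
4 | 3-bromobut-3-en-1-ol | OCCC(Br)=C | starting material
5 | 3-bromobut-3-enal | O=CCC(Br)=C | intermediate
6 | dibutyl[(3-methylcyclohexa-1,3-dien-1-yl)oxy]borane (boron dienolate, not isolated) | CCCCB(CCCC)OC1=CC(C)=CCC1 | intermediate
7 | rac-anti-2-(3-bromo-1-hydroxybut-3-en-1-yl)-3-methylcyclohex-3-en-1-one (racemate written as both enantiomers) | O=C1CCC=C(C)[C@H]1[C@@H](O)CC(Br)=C.O=C1CCC=C(C)[C@@H]1[C@H](O)CC(Br)=C | intermediate
8 | (2S)-2-[(1S)-3-bromo-1-hydroxybut-3-en-1-yl]-3-methylcyclohex-3-en-1-one | O=C1CCC=C(C)[C@H]1[C@@H](O)CC(Br)=C | intermediate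
9 | (1R,2S)-2-[(1S)-3-bromo-1-hydroxybut-3-en-1-yl]-3-methyl-1-(propan-2-yl)cyclohex-3-en-1-ol | CC(C)[C@]1(O)CCC=C(C)[C@H]1[C@@H](O)CC(Br)=C | intermediate
10 | (4S,4aS,8aR)-4-(2-bromoprop-2-en-1-yl)-2,2,5-trimethyl-8a-(propan-2-yl)-4a,7,8,8a-tetrahydro-4H-1,3-benzodioxine (O4,O6-acetonide of 9) | CC(C)[C@]12CCC=C(C)[C@H]1[C@H](CC(Br)=C)OC(C)(C)O2 | intermediate
11 | 1,10-epoxide of 10, oxirane oxygen cis to H5 and isopropyl, trans to C6 and O4 (1R,4R,5S,6S,10S) | CC(C)[C@]12CC[C@@H]3O[C@]3(C)[C@H]1[C@H](CC(Br)=C)OC(C)(C)O2 | intermediate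
12 | (4S,4aS,5S,7aR)-4-(2-bromoprop-2-en-1-yl)-2,2,5-trimethyl-7a-(propan-2-yl)hexahydrocyclopenta[d][1,3]dioxine-5-carbaldehyde | CC(C)[C@]12CC[C@](C)(C=O)[C@H]1[C@H](CC(Br)=C)OC(C)(C)O2 | intermediate
13 | (4S,4aS,5S,7aR)-2,2,5-trimethyl-4-(2-methylprop-2-en-1-yl)-7a-(propan-2-yl)hexahydrocyclopenta[d][1,3]dioxine-5-carbaldehyde | CC(C)[C@]12CC[C@](C)(C=O)[C@H]1[C@H](CC(C)=C)OC(C)(C)O2 | intermediate
14 | vinyl carbinol of 13, both C10 epimers | CC(C)[C@]12CC[C@](C)(C(O)C=C)[C@H]1[C@H](CC(C)=C)OC(C)(C)O2 | intermediate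
15 | vinyl ketone, 1-[(4S,4aS,5S,7aR)-2,2,5-trimethyl-4-(2-methylprop-2-en-1-yl)-7a-(propan-2-yl)hexahydrocyclopenta[d][1,3]dioxin-5-yl]prop-2-en-1-one | CC(C)[C@]12CC[C@](C)(C(=O)C=C)[C@H]1[C@H](CC(C)=C)OC(C)(C)O2 | intermediate
16 | (10R)-allylic alcohol, (1R)-1-[(4S,4aS,5S,7aR)-2,2,5-trimethyl-4-(2-methylprop-2-en-1-yl)-7a-(propan-2-yl)hexahydrocyclopenta[d][1,3]dioxin-5-yl]prop-2-en-1-ol | CC(C)[C@]12CC[C@](C)([C@H](O)C=C)[C@H]1[C@H](CC(C)=C)OC(C)(C)O2 | intermediate
17 | acetate of 16 | CC(C)[C@]12CC[C@](C)([C@H](OC(C)=O)C=C)[C@H]1[C@H](CC(C)=C)OC(C)(C)O2 | intermediate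
18 | O4,O6-isopropylidene acetal of 19 (trans-fused hydroazulene, 1S,4R,5S,6S,10R) | CC1(C)O[C@H]2CC(C)=C[C@@H](OC(C)=O)[C@@]3(C)CC[C@@](O1)(C(C)C)[C@H]23 | intermediate
19 | (3R,3aS,4S,8R,8aS)-3,4-dihydroxy-6,8a-dimethyl-3-(propan-2-yl)-1,2,3,3a,4,5,8,8a-octahydroazulen-8-yl acetate | O[C@H]1CC(C)=C[C@@H](OC(C)=O)[C@@]2(C)CC[C@@](O)(C(C)C)[C@H]12 | intermediate
20 | 4-methoxybenzoyl chloride | COc1ccc(C(Cl)=O)cc1 | starting material
21 | (3R,3aS,4S,8R,8aS)-8-acetoxy-3-hydroxy-6,8a-dimethyl-3-(propan-2-yl)-1,2,3,3a,4,5,8,8a-octahydroazulen-4-yl 4-methoxybenzoate | COc1ccc(C(=O)O[C@H]2CC(C)=C[C@@H](OC(C)=O)[C@@]3(C)CC[C@@](O)(C(C)C)[C@H]23)cc1 | target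

Total steps: 17. Longest linear sequence: 16 steps (steps 1, 2 and 4–17).

Steps most likely to fail

Step 9. Hydride migration from C10, proton loss next to C1, or Lewis-acid opening of the acetal with participation of the axial O4 may compete with the alkyl shift.
- The fallback replaces the cationic shift with an anionic ring contraction, a Favorskii rearrangement, that forms the same C1–C2 bond. It sets out from 10 and returns at 12.
- Hydroboration–oxidation of C1=C10 from the face of H5 (BH3·THF, then NaOH, H2O2) gives the secondary C10 alcohol F1.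
- Dess–Martin oxidation gives the 2-methylcyclohexanone-type C10 ketone F2.
- Chlorination at the more substituted α-carbon from the same open face (SO2Cl2, CH2Cl2, 0 °C) gives the tertiary α-chloro ketone F3.
- With NaOMe in Et2O the C2 enolate displaces chloride with inversion to a cyclopropanone. Methoxide opens this towards the less substituted carbanion and gives the ring-contracted methyl ester F4.
- DIBAL-H at −78 °C takes F4 to aldehyde 12.

Step 15. Slow loading of ruthenium on the vinyl group next to the quaternary centre, intermolecular metathesis, or strain from the dioxane may hold back closure of the trisubstituted cycloheptene.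
- The fallback closes the ring one oxidation level higher, before C10 is a stereocentre. It sets out from 15 and returns at 18.
- Ring-closing metathesis of the less encumbered vinyl ketone (same catalyst, toluene, 80 °C) gives the β-methylcycloheptenone F5.
- Corey–Bakshi–Shibata reduction with the (S)-oxazaborolidine and catecholborane, relying on reagent control with C1 as the large group, gives the (10R)-cycloheptenol F6.
- Acetylation as in step 14 gives 18.

Step 5. Poor discrimination of the enantiomers or sluggish acylation of the hindered carbinol may leave material of low enantiomeric purity.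
- The fallback moves the resolution to the epoxidation. It sets out from 7 and returns at 11.
- The conditions of steps 6 and 7 applied to the racemate give the racemic diol F7 and the racemic acetonide F8.
- A Shi epoxidation (chiral ketone catalyst, Oxone, buffered MeCN–dimethoxymethane–H2O, 0 °C) is stopped short of half conversion. It uses the enantiomer of the fructose-derived ketone that matches the (4R,5S,6S)-alkene, which by the spiro transition-state model is the L-series ketone.
- This resolves the substrate kinetically, a behaviour known for 1,6-disubstituted cyclohexenes, and delivers 11 directly.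

Further compounds
F1 | step 9 | C10 alcohol from hydroboration of 10, H1 and O10 cis to H5 | CC(C)[C@]12CC[C@H](O)[C@@H](C)[C@H]1[C@H](CC(Br)=C)OC(C)(C)O2
F2 | step 9 | C10 ketone (2-methylcyclohexanone type), methyl trans to H5 | CC(C)[C@]12CCC(=O)[C@@H](C)[C@H]1[C@H](CC(Br)=C)OC(C)(C)O2
F3 | step 9 | 1-chloro C10 ketone, chlorine cis to H5 | CC(C)[C@]12CCC(=O)[C@](C)(Cl)[C@H]1[C@H](CC(Br)=C)OC(C)(C)O2
F4 | step 9 | methyl (4S,4aS,5S,7aR)-4-(2-bromoprop-2-en-1-yl)-2,2,5-trimethyl-7a-(propan-2-yl)hexahydrocyclopenta[d][1,3]dioxine-5-carboxylate | CC(C)[C@]12CC[C@](C)(C(=O)OC)[C@H]1[C@H](CC(Br)=C)OC(C)(C)O2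
F5 | step 15 | tricyclic C10 enone (O4,O6-acetonide, 1S,4R,5S,6S) | CC1(C)O[C@H]2CC(C)=CC(=O)[C@@]3(C)CC[C@@](O1)(C(C)C)[C@H]23
F6 | step 15 | tricyclic (10R)-allylic alcohol (O4,O6-acetonide) | CC1(C)O[C@H]2CC(C)=C[C@@H](O)[C@@]3(C)CC[C@@](O1)(C(C)C)[C@H]23
F7 | step 5 | racemic diol (racemate of 9, written as both enantiomers) | CC(C)[C@]1(O)CCC=C(C)[C@H]1[C@@H](O)CC(Br)=C.CC(C)[C@@]1(O)CCC=C(C)[C@@H]1[C@H](O)CC(Br)=C
F8 | step 5 | racemic acetonide (racemate of 10, written as both enantiomers) | CC(C)[C@]12CCC=C(C)[C@H]1[C@H](CC(Br)=C)OC(C)(C)O2.CC(C)[C@@]12CCC=C(C)[C@@H]1[C@@H](CC(Br)=C)OC(C)(C)O2
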